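The data were generated by integration with constants of no real substance.

With their charges alike, temperature and time say how much G has gone from each of the flasks asked about. How much of that became D is a second question, so I reckon the two apart.

| flask | G | E | temperature | remark | time |
|---|---|---|---|---|---|
| oak | 0.21 M | 0.16 M | 25 °C | run made earlier |  |
| larch | 0.21 M | 0.63 M | 58 °C | run made earlier |  |
| cedar | 0.32 M | 0.315 M | 25 °C | run made earlier |  |
| Sunday's | 0.21 M | 0.315 M | 40 °C |  | 3.0 min |
| Saturday's | 0.21 M | 0.315 M | 10 °C |  | 3.0 min |
| Wednesday's | 0.21 M | 0.315 M | 70 °C |  | 3.0 min |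

oak run (percent of the G charged)

| time / min | D / % | G / % |
|---|---|---|
| 0.500 | 6 | 75 |
| 0.667 | 3 | 69 |
| 1.00 | 3 | 57 |
| 2.00 | 7 | 37 |
| 3.00 | 10 | 30 |
| 4.00 | 8 | 25 |
| 6.00 | 11 | 17 |

larch run (percent of the G charged)

| time / s | D / % | G / % |
|---|---|---|
| 10.0 | 15 | 20 |
| 12.0 | 11 | 17 |
| 20.0 | 13 | 8 |
| 30.0 | 17 | 1 |
| 50.0 | 16 | 3 |
| 60.0 | 17 | 2 |
| 80.0 | 16 | 0 |

cedar run (percent of the G charged)

| time / min | D / % | G / % |
|---|---|---|
| 0.500 | 4 | 64 |
| 2.00 | 10 | 27 |
| 3.00 | 8 | 19 |
| 4.00 | 11 | 13 |
| 6.00 | 13 | 10 |

(readings scatter by 1.5 percentage points)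

- percent here means G units held: one X counts as two
- steps under discussion: G + E -> L; 2 G -> X; G + E -> D; G + E -> Z

- the flask with the highest amount of D, in percent of the G charged ("all alike" if they lie within 1.5 percentage points) (Sunday's / Saturday's / Wednesday's / all alike)
- final D, as a percentage of the G charged, in Sunday's
- final D, as a percentage of the G charged, in Saturday's
- final D, as a percentage of the G charged, in Wednesday's

My carried quantity is the D share, the selectivity: D divided by the G consumed, read late in a run. The last larch reading gives the high value and the last oak reading the low one, each carrying the scatter of its readings. I assume the flasks asked about lie between them: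

D share, high: 16.0 %
D share, low: 13.3 %

For the G consumed I treat the loss as second order, with κ the inverse of the fraction of G left, less one, per unit time. I read it from oak and larch at 3.00 min and 20.0 s. Larch has [E] higher by a factor of 3.94, so I divide that out to leave the heat factor, and spread it evenly over the degrees. In temperature, Sunday's lies as far above oak as Saturday's lies below it.

κ, oak: 0.778 min⁻¹
κ, larch: 34.5 min⁻¹
heat factor, oak to larch: 11.3
factor for that step of temperature: 3.01

For Sunday's, the top of the bracket has all G consumed and the bottom counts no gain from E. I place the hotter Wednesday's in the same bracket: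

from 11.6 % to 16.0 %

For Saturday's, the bottom counts no gain from E and the top counts the full gain:

from 5.79 % to 9.67 %

So by my reckoning Saturday's comes lowest, while the bracket does not separate Sunday's from Wednesday's.

The forecast names Wednesday's, with 15 % for Sunday's and 15.5 % for Wednesday's inside my bracket and 10 % for Saturday's just above it, and adds: “Those two are close, so the choice of Wednesday's is tentative.”

The flasks give Sunday's the most D: 14.8 % there, 8.42 % in Saturday's and 10.0 % in Wednesday's, which falls below my bracket.

    G + E → L (k = 0.170 M⁻¹ s⁻¹, Ea = 72.0 kJ mol⁻¹)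
    2 G → X (k = 0.630 M⁻¹ s⁻¹, Ea = 65.0 kJ mol⁻¹)
    G + E → D (k = 0.0800 M⁻¹ s⁻¹, Ea = 49.0 kJ mol⁻¹)
    G + E → Z (k = 0.160 M⁻¹ s⁻¹, Ea = 59.0 kJ mol⁻¹)
    (constants at 70 °C)

Wednesday's D share is 10.0 % of the G consumed, against the 16.0 % I carried. From the coldest flask to the hottest, G + E → D speeds up by a factor of 38 and G + E → L by 210. After 3.00 min, L stands at 3.24 % in Saturday's and 21.3 % in Wednesday's. In a flask like Saturday's kept at 35 °C, the carried share times the G consumed after 3.00 min gives 14.8 %, and that flask then holds 15.0 % of D.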